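**Falling target.** 54 % of target stands in the alder flask at 30.0 min, but 27 % at 80.0 min. So my decision for the next flask is when to stop it; the charge stays as it is.

- alder: substrate 0.14 M; enzyme 0.071 mol%; the very flask that is asked about, followed so far
- flask: substrate 0.14 M; enzyme 0.071 mol%; time 8.0 h

alder run (percent of the substrate charged)

| time / min | target / % | substrate / % |
|---|---|---|
| 6.00 | 22 | 73 |
| 15.0 | 46 | 45 |
| 30.0 | 54 | 10 |
| 50.0 | 37 | 5 |
| 60.0 | 33 | 0 |
| 80.0 | 27 | 0 |

(each reading ± 2 percentage points)

- the analysis behind the earlier runs scatters by 2 percentage points, standard deviation
- on the list of suspects stand: target <-> isomer of the product; substrate + enzyme -> target + enzyme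

- the best time, 8.0 h at the latest, for target
- the amount of target, in percent of the substrate charged, at that time

**Two rates.** On the suspected steps, substrate makes target and target drains to isomer of the product, which is what the balance of the readings misses. Between 15.0 min and 30.0 min substrate loses 35 percentage points while isomer gains 27 points, which gives 1.30. This is my making-to-draining ratio: substrate lost per isomer gained over a window. On these steps target rises over a window while the ratio stands above 1, as it does here.

**The drift.** From 30.0 min to 50.0 min the ratio reads 0.227, a rough number, since substrate loses 5 points against a scatter of 2 points. Interpolating its logarithm between the window middles, I estimate that the ratio crosses 1 at 25.1 min. I stop there, a harvest under kinetic control, and expect target near 54 %.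

**The flask.** The forecast says 0.43 h (0.33 h to 0.53 h) and 53 % (49 % to 57 %), after a reading that “nudges this later and higher”. The flask peaks at 26.9 min, against my 25.1 min, with 54.7 % of target.

    target ⇌ isomer of the product (K = 4.70, k = 0.0310 min⁻¹)
    substrate + enzyme → target + enzyme, rate k2*[substrate]*[enzyme]/(1 + ([substrate]/Km2)) (0.0860 M, k = 1200 L mol⁻¹ min⁻¹)

**Level rates.** At 0.211 h the flask makes target 2.70 times faster than it uses it up, each step taken net. At 0.449 h, with substrate 15.9 %, target 54.7 % and isomer 29.4 %, the equations give a ratio of 1.00. The enzyme stands in the rate of making and not in that of draining; scaled by the loading, my window ratio of 1.30 becomes 2.19 at like contents in the neighbouring flask with 0.12 mol% of enzyme, whose target reaches 65.1 %.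

The readings were computed for substances that don't exist; the scatter is artificial.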